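The cyclohexane ring (locants: C1 carries the side chain, C3 bromine, C4 chlorine and methyl) is cut at C1–C2 and C4–C5. Ring C3 is read as the carbonyl of a pentan-3-one unit, its α-carbons being C2 and C4 with the methyl group, and C1–C6–C5 as an enal. One aminocatalytic Michael/aldol condensation joins a tert-butyl β-keto ester to a γ-hydroxy enal that already holds the quaternary carbinol, built from (S)-lactate by chelation control; it closes the ring and sets C1. The enone that results is turned into the trans-diequatorial bromochloride through reduction, radical hydrobromination and a 1,2-bromine shift with chloride capture.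

Key step: step 6

Remark: it is assumed that catalyst control overrides the influence of the stereocentres already present in steps 6, 8 and 10. Direct bromochlorination of a ring alkene is avoided on purpose, because trans-diaxial opening would put bromine trans to the side chain.

Step 1
Reactants: 1 ethyl (2S)-2-hydroxypropanoate, 2 2-(bromomethyl)naphthalene
Product: 3 ethyl (2S)-2-(naphthalen-2-ylmethoxy)propanoate
Conditions: Ag2O, Et2O, rt, dark
Reagents that add atoms: none
Why: Williamson-type O-alkylation under neutral silver oxide conditions should leave the lactate stereocentre untouched and installs a chelating, acid-stable, DDQ-cleavable naphthylmethyl ether.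

Step 2
Reactants: 3 ethyl (2S)-2-(naphthalen-2-ylmethoxy)propanoate, 4 3,3-diethoxyprop-1-yne
Product: 6 (5S)-1,1-diethoxy-5-(naphthalen-2-ylmethoxy)hex-2-yn-4-one, via lithium acetylide 5 (not isolated)
Conditions: n-BuLi, THF, −78 °C; then 3, −78 °C; aq. NH4Cl
Reagents that add atoms: none
Why: Acylation of an alkynyllithium by an α-alkoxy ester, in which the lithium-chelated tetrahedral intermediate should persist at −78 °C so that the ynone is released only on quenching and a second addition is avoided.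

Step 3
Reactants: 6 (5S)-1,1-diethoxy-5-(naphthalen-2-ylmethoxy)hex-2-yn-4-one, 7 allylmagnesium bromide
Product: 8 (4R,5S)-1,1-diethoxy-5-(naphthalen-2-ylmethoxy)-4-(prop-2-en-1-yl)hex-2-yn-4-ol
Conditions: CH2Cl2/Et2O, −78 °C
Reagents that add atoms: none
Why: Chelation-controlled Grignard 1,2-addition to an α-alkoxy ketone: magnesium bridges the carbonyl and ether oxygens and the allyl group should enter from the face of the α-hydrogen, anti to the methyl group, which sets the quaternary carbinol (4R).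

Step 4
Reactants: 8 (4R,5S)-1,1-diethoxy-5-(naphthalen-2-ylmethoxy)-4-(prop-2-en-1-yl)hex-2-yn-4-ol
Product: 9 (2E,4R,5S)-1,1-diethoxy-5-(naphthalen-2-ylmethoxy)-4-(prop-2-en-1-yl)hex-2-en-4-ol
Conditions: NaAlH2(OCH2CH2OMe)2 (Red-Al), THF, 0 °C to rt; aq. potassium sodium tartrate
Reagents that add atoms: none
Why: Hydroxyl-directed trans-hydroalumination of a propargylic alcohol should give the (E)-alkene only and leave the acetal and the terminal alkene untouched.

Step 5
Reactants: 9 (2E,4R,5S)-1,1-diethoxy-5-(naphthalen-2-ylmethoxy)-4-(prop-2-en-1-yl)hex-2-en-4-ol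
Product: 10 (2E,4R,5S)-4-hydroxy-5-(naphthalen-2-ylmethoxy)-4-(prop-2-en-1-yl)hex-2-enal
Conditions: aq. citric acid (pH about 3), THF, rt
Reagents that add atoms: water, O
Why: Mild acid-catalysed acetal hydrolysis should release the conjugated (E)-enal without ionising the tertiary allylic alcohol, whose cation would be destabilised by the acceptor.

Step 6
Reactants: 10 (2E,4R,5S)-4-hydroxy-5-(naphthalen-2-ylmethoxy)-4-(prop-2-en-1-yl)hex-2-enal, 11 tert-butyl 3-oxopentanoate
Product: 13 (5S)-5-[(2S,3R)-3-hydroxy-2-(naphthalen-2-ylmethoxy)hex-5-en-3-yl]-2-methylcyclohex-2-en-1-one, via Michael adduct 12 (not isolated)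
Conditions: (R)-2-{bis[3,5-bis(trifluoromethyl)phenyl](trimethylsilyloxy)methyl}pyrrolidine (10 mol%), PhCO2H (10 mol%), toluene, rt; then TsOH·H2O (20 mol%), toluene, 80 °C
Reagents that add atoms: none
Why: The amine condenses with 10 to an (E)-iminium ion, the enol of 11 adds through its doubly activated carbon to the β-carbon (Michael addition, bond ring C1–C2) to give 12, and under acid the ethyl ketone enolises toward its CH2 group, which attacks the aldehyde (bond ring C4–C5), followed by dehydration and loss of isobutene and CO2. The closest known reaction type is the aminocatalytic Michael/aldol condensation of β-keto esters with enals to 5-substituted cyclohex-2-enones, a formal [3+3] Robinson-type annulation. The ring closes by a 6-(enolendo)-exo-trig aldol addition. The only new stereocentre, ring C1, is set in the Michael step by the catalyst, whose diaryl(silyloxy)methyl group shields one face of the iminium ion, so that the (R)-catalyst should give (5S). The step needs 1,4- rather than 1,2-addition and aldolisation through the ethyl CH2 group; iminium activation and the irreversible dehydration/decarboxylation toward the conjugated enone secure both, while the fully substituted γ-carbon is the main risk.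

Step 7
Reactants: 13 (5S)-5-[(2S,3R)-3-hydroxy-2-(naphthalen-2-ylmethoxy)hex-5-en-3-yl]-2-methylcyclohex-2-en-1-one, 14 2-methylbut-2-ene
Product: 15 (5S)-5-[(2S,3R)-3-hydroxy-6-methyl-2-(naphthalen-2-ylmethoxy)hept-5-en-3-yl]-2-methylcyclohex-2-en-1-one
Conditions: second-generation Grubbs catalyst RuCl2(=CHPh)(H2IMes)(PCy3) (5 mol%), excess 14, CH2Cl2, 40 °C
Reagents that add atoms: none
Why: Olefin cross-metathesis of the monosubstituted alkene with 2-methylbut-2-ene as prenyl donor should leave the electron-poor trisubstituted enone untouched.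

Step 8
Reactants: 15 (5S)-5-[(2S,3R)-3-hydroxy-6-methyl-2-(naphthalen-2-ylmethoxy)hept-5-en-3-yl]-2-methylcyclohex-2-en-1-one
Product: 16 (5S)-5-[(2R,3S)-1-[(2S)-3,3-dimethyloxiran-2-yl]-2-hydroxy-3-(naphthalen-2-ylmethoxy)butan-2-yl]-2-methylcyclohex-2-en-1-one
Conditions: ent-Shi ketone (1,2:4,5-di-O-isopropylidene-β-L-erythro-2,3-hexodiulo-2,6-pyranose, from L-sorbose, 30 mol%), Oxone (2KHSO5·KHSO4·K2SO4), K2CO3, Bu4NHSO4, MeCN/dimethoxymethane/aq. Na2B4O7 buffer, 0 °C
Reagents that add atoms: potassium peroxymonosulfate, [K+].OOS(=O)(=O)[O-]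
Why: Shi asymmetric epoxidation by the chiral dioxirane should take the electron-rich trisubstituted alkene in preference to the enone, and the spiro transition state of the ent-ketone should give the (S)-epoxide.

Step 9
Reactants: 16 (5S)-5-[(2R,3S)-1-[(2S)-3,3-dimethyloxiran-2-yl]-2-hydroxy-3-(naphthalen-2-ylmethoxy)butan-2-yl]-2-methylcyclohex-2-en-1-one
Product: 17 (5S)-5-[(2S,3R,5R)-5-bromo-3,6-dihydroxy-6-methyl-2-(naphthalen-2-ylmethoxy)heptan-3-yl]-2-methylcyclohex-2-en-1-one
Conditions: Li2NiBr4, THF, 0 °C to rt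
Reagents that add atoms: dilithium tetrabromonickelate, [Li+].[Li+].[Ni+2].[Br-].[Br-].[Br-].[Br-]
Why: SN2 opening of the epoxide by soft bromide at the less substituted carbon with inversion should give the (R)-secondary bromide next to the tertiary alcohol.

Step 10
Reactants: 17 (5S)-5-[(2S,3R,5R)-5-bromo-3,6-dihydroxy-6-methyl-2-(naphthalen-2-ylmethoxy)heptan-3-yl]-2-methylcyclohex-2-en-1-one
Product: 18 (1R,5S)-5-[(2S,3R,5R)-5-bromo-3,6-dihydroxy-6-methyl-2-(naphthalen-2-ylmethoxy)heptan-3-yl]-2-methylcyclohex-2-en-1-ol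
Conditions: (S)-2-methyl-CBS-oxazaborolidine (20 mol%), BH3·SMe2 (excess), THF, −30 °C; MeOH
Reagents that add atoms: none
Why: Corey–Bakshi–Shibata reduction, a reagent-controlled 1,2-reduction of the α-methyl enone in which the (S)-oxazaborolidine should deliver hydride to the face cis to the side chain and give the trans (1R) allylic alcohol with a pseudoaxial hydroxyl.

Step 11
Reactants: 18 (1R,5S)-5-[(2S,3R,5R)-5-bromo-3,6-dihydroxy-6-methyl-2-(naphthalen-2-ylmethoxy)heptan-3-yl]-2-methylcyclohex-2-en-1-ol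
Product: 19 (1R,2R,5S)-2-bromo-5-[(2S,3R,5R)-5-bromo-3,6-dihydroxy-6-methyl-2-(naphthalen-2-ylmethoxy)heptan-3-yl]-2-methylcyclohexan-1-ol
Conditions: Co(acac)2 (30 mol%), t-BuOOH, Et3SiH, TsBr, n-PrOH, rt
Reagents that add atoms: 4-methylbenzenesulfonyl bromide, Cc1ccc(cc1)S(=O)(=O)Br
Why: Mukaiyama-type hydrogen-atom-transfer Markovnikov hydrobromination, in which the tertiary radical at ring C4 should take bromine from TsBr on the axial face anti to the axial hydroxyl at ring C3 and so give the trans-diaxial bromohydrin with bromine cis to the side chain.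

Step 12
Reactants: 19 (1R,2R,5S)-2-bromo-5-[(2S,3R,5R)-5-bromo-3,6-dihydroxy-6-methyl-2-(naphthalen-2-ylmethoxy)heptan-3-yl]-2-methylcyclohexan-1-ol
Product: 21 (2S,3R,5R)-5-bromo-3-[(1S,3S,4S)-3-bromo-4-chloro-4-methylcyclohexyl]-6-methyl-2-(naphthalen-2-ylmethoxy)heptane-3,6-diol, via axial mesylate 20 (not isolated)
Conditions: MsCl, Et3N, CH2Cl2, −20 °C; then LiCl, DMF, 0 °C to rt
Reagents that add atoms: lithium chloride, [Li+].[Cl-]
Why: Deoxychlorination with neighbouring-group participation, in which the axial tertiary bromine, antiperiplanar to the axial mesylate, should bridge to a bromonium ion on the face cis to the side chain that chloride opens at the tertiary carbon (Markovnikov) from the opposite face, a net 1,2-bromine shift that sets ring C3 (Br) and ring C4 (Cl) as the trans-diequatorial pair; only the secondary alcohol is sulfonylated.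

Step 13
Reactants: 21 (2S,3R,5R)-5-bromo-3-[(1S,3S,4S)-3-bromo-4-chloro-4-methylcyclohexyl]-6-methyl-2-(naphthalen-2-ylmethoxy)heptane-3,6-diol
Product: 22 (2S,3R,5R)-5-bromo-3-[(1S,3S,4S)-3-bromo-4-chloro-4-methylcyclohexyl]-6-methylheptane-2,3,6-triol
Conditions: DDQ, CH2Cl2/pH 7 phosphate buffer, 0 °C to rt
Reagents that add atoms: none
Why: Oxidative cleavage of the naphthylmethyl ether by DDQ (hydride abstraction, then hydrolysis of the oxocarbenium ion) should spare the alkyl halides and the tertiary alcohols.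

Step 14
Reactants: 22 (2S,3R,5R)-5-bromo-3-[(1S,3S,4S)-3-bromo-4-chloro-4-methylcyclohexyl]-6-methylheptane-2,3,6-triol
Product: 23 (3R,5R)-5-bromo-3-[(1S,3S,4S)-3-bromo-4-chloro-4-methylcyclohexyl]-3,6-dihydroxy-6-methylheptan-2-one
Conditions: Dess–Martin periodinane, pyridine, CH2Cl2, 0 °C to rt
Reagents that add atoms: none
Why: Dess–Martin oxidation of the only secondary alcohol should give the methyl ketone, the tertiary alcohols being inert, and removes the sacrificial lactate stereocentre.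

Compound list
1 | ethyl (2S)-2-hydroxypropanoate | C[C@H](O)C(=O)OCC | starting material
2 | 2-(bromomethyl)naphthalene | BrCc1ccc2ccccc2c1 | starting material
3 | ethyl (2S)-2-(naphthalen-2-ylmethoxy)propanoate | C[C@H](OCc1ccc2ccccc2c1)C(=O)OCC | intermediate
4 | 3,3-diethoxyprop-1-yne | C#CC(OCC)OCC | starting material
5 | lithium 3,3-diethoxyprop-1-yn-1-ide | [Li]C#CC(OCC)OCC | intermediate
6 | (5S)-1,1-diethoxy-5-(naphthalen-2-ylmethoxy)hex-2-yn-4-one | C[C@H](OCc1ccc2ccccc2c1)C(=O)C#CC(OCC)OCC | intermediate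
7 | allylmagnesium bromide | C=CC[Mg]Br | starting material
8 | (4R,5S)-1,1-diethoxy-5-(naphthalen-2-ylmethoxy)-4-(prop-2-en-1-yl)hex-2-yn-4-ol | C[C@H](OCc1ccc2ccccc2c1)[C@@](O)(CC=C)C#CC(OCC)OCC | intermediate
9 | (2E,4R,5S)-1,1-diethoxy-5-(naphthalen-2-ylmethoxy)-4-(prop-2-en-1-yl)hex-2-en-4-ol | C[C@H](OCc1ccc2ccccc2c1)[C@@](O)(CC=C)/C=C/C(OCC)OCC | intermediate
10 | (2E,4R,5S)-4-hydroxy-5-(naphthalen-2-ylmethoxy)-4-(prop-2-en-1-yl)hex-2-enal | C[C@H](OCc1ccc2ccccc2c1)[C@@](O)(CC=C)/C=C/C=O | intermediate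
11 | tert-butyl 3-oxopentanoate | CCC(=O)CC(=O)OC(C)(C)C | starting material
12 | tert-butyl 2-[(3S,4R,5S)-4-hydroxy-5-(naphthalen-2-ylmethoxy)-1-oxo-4-(prop-2-en-1-yl)hexan-3-yl]-3-oxopentanoate (Michael adduct, epimers at the keto ester carbon) | C[C@H](OCc1ccc2ccccc2c1)[C@@](O)(CC=C)[C@@H](CC=O)C(C(=O)OC(C)(C)C)C(=O)CC | intermediate
13 | (5S)-5-[(2S,3R)-3-hydroxy-2-(naphthalen-2-ylmethoxy)hex-5-en-3-yl]-2-methylcyclohex-2-en-1-one | C[C@H](OCc1ccc2ccccc2c1)[C@@](O)(CC=C)[C@H]1CC=C(C)C(=O)C1 | intermediate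
14 | 2-methylbut-2-ene | CC=C(C)C | starting material
15 | (5S)-5-[(2S,3R)-3-hydroxy-6-methyl-2-(naphthalen-2-ylmethoxy)hept-5-en-3-yl]-2-methylcyclohex-2-en-1-one | C[C@H](OCc1ccc2ccccc2c1)[C@@](O)(CC=C(C)C)[C@H]1CC=C(C)C(=O)C1 | intermediate
16 | (5S)-5-[(2R,3S)-1-[(2S)-3,3-dimethyloxiran-2-yl]-2-hydroxy-3-(naphthalen-2-ylmethoxy)butan-2-yl]-2-methylcyclohex-2-en-1-one | C[C@H](OCc1ccc2ccccc2c1)[C@@](O)(C[C@@H]1OC1(C)C)[C@H]1CC=C(C)C(=O)C1 | intermediate
17 | (5S)-5-[(2S,3R,5R)-5-bromo-3,6-dihydroxy-6-methyl-2-(naphthalen-2-ylmethoxy)heptan-3-yl]-2-methylcyclohex-2-en-1-one | C[C@H](OCc1ccc2ccccc2c1)[C@@](O)(C[C@@H](Br)C(C)(C)O)[C@H]1CC=C(C)C(=O)C1 | intermediate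
18 | (1R,5S)-5-[(2S,3R,5R)-5-bromo-3,6-dihydroxy-6-methyl-2-(naphthalen-2-ylmethoxy)heptan-3-yl]-2-methylcyclohex-2-en-1-ol | C[C@H](OCc1ccc2ccccc2c1)[C@@](O)(C[C@@H](Br)C(C)(C)O)[C@H]1CC=C(C)[C@H](O)C1 | intermediate
19 | (1R,2R,5S)-2-bromo-5-[(2S,3R,5R)-5-bromo-3,6-dihydroxy-6-methyl-2-(naphthalen-2-ylmethoxy)heptan-3-yl]-2-methylcyclohexan-1-ol | C[C@H](OCc1ccc2ccccc2c1)[C@@](O)(C[C@@H](Br)C(C)(C)O)[C@H]1CC[C@@](C)(Br)[C@H](O)C1 | intermediate
20 | (1R,2R,5S)-2-bromo-5-[(2S,3R,5R)-5-bromo-3,6-dihydroxy-6-methyl-2-(naphthalen-2-ylmethoxy)heptan-3-yl]-2-methylcyclohexyl methanesulfonate | C[C@H](OCc1ccc2ccccc2c1)[C@@](O)(C[C@@H](Br)C(C)(C)O)[C@H]1CC[C@@](C)(Br)[C@H](OS(C)(=O)=O)C1 | intermediate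
21 | (2S,3R,5R)-5-bromo-3-[(1S,3S,4S)-3-bromo-4-chloro-4-methylcyclohexyl]-6-methyl-2-(naphthalen-2-ylmethoxy)heptane-3,6-diol | C[C@H](OCc1ccc2ccccc2c1)[C@@](O)(C[C@@H](Br)C(C)(C)O)[C@H]1CC[C@](C)(Cl)[C@@H](Br)C1 | intermediate
22 | (2S,3R,5R)-5-bromo-3-[(1S,3S,4S)-3-bromo-4-chloro-4-methylcyclohexyl]-6-methylheptane-2,3,6-triol | C[C@H](O)[C@@](O)(C[C@@H](Br)C(C)(C)O)[C@H]1CC[C@](C)(Cl)[C@@H](Br)C1 | intermediate
23 | (3R,5R)-5-bromo-3-[(1S,3S,4S)-3-bromo-4-chloro-4-methylcyclohexyl]-3,6-dihydroxy-6-methylheptan-2-one | CC(=O)[C@@](O)(C[C@@H](Br)C(C)(C)O)[C@H]1CC[C@](C)(Cl)[C@@H](Br)C1 | target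

Total step count: 14. Longest linear sequence: 14 steps (from 1).

Steps most likely to fail

Step 6. The conjugate addition may be too slow, because the β-carbon of 10 sits next to a fully substituted carbinol carbon. The free tertiary hydroxyl may also hold the adduct as a lactol before the aldol condensation. The fallback sets out from 6 and builds the ring on a less hindered acceptor, adding the allyl group afterwards.
- Luche reduction of 6 (NaBH4, CeCl3·7H2O) should give the propargylic alcohol (4RS,5S)-1,1-diethoxy-5-(naphthalen-2-ylmethoxy)hex-2-yn-4-ol F1, as both carbinol epimers, which converge later.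
- Red-Al reduction gives the (E)-allylic alcohol (2E,4RS,5S)-1,1-diethoxy-5-(naphthalen-2-ylmethoxy)hex-2-en-4-ol F2.
- Silylation (t-BuMe2SiCl, imidazole) gives the silyl ether (2E,4RS,5S)-4-[tert-butyl(dimethyl)silyloxy]-1,1-diethoxy-5-(naphthalen-2-ylmethoxy)hex-2-ene F3.
- Citric acid hydrolysis gives the γ-silyloxy enal (2E,4RS,5S)-4-[tert-butyl(dimethyl)silyloxy]-5-(naphthalen-2-ylmethoxy)hex-2-enal F4, whose γ-carbon is only secondary.
- The same aminocatalytic Michael/aldol condensation with 11 gives the enone (5S)-5-[(1RS,2S)-1-[tert-butyl(dimethyl)silyloxy]-2-(naphthalen-2-ylmethoxy)propyl]-2-methylcyclohex-2-en-1-one F5.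
- HF·pyridine gives the alcohol (5S)-5-[(1RS,2S)-1-hydroxy-2-(naphthalen-2-ylmethoxy)propyl]-2-methylcyclohex-2-en-1-one F6.
- Dess–Martin oxidation gives the diketone (5S)-2-methyl-5-[(2S)-2-(naphthalen-2-ylmethoxy)propanoyl]cyclohex-2-en-1-one F7.
- Chelation-controlled addition of 7 (one equivalent, −78 °C) to the α-alkoxy ketone, which should react before the less electrophilic α-methyl enone, comes back to the route at 13.

Step 12. Chloride may open the bromonium ion at the secondary carbon (trans-diaxial opening) instead of the tertiary one, and the tertiary bromide may be lost by elimination. The fallback sets out from 19 and accepts the diaxial regioisomer (2S,3R,5R)-5-bromo-3-[(1S,3R,4R)-4-bromo-3-chloro-4-methylcyclohexyl]-6-methyl-2-(naphthalen-2-ylmethoxy)heptane-3,6-diol F8, formed from mesylate 20 with Et4NCl in CH2Cl2. F8 is then isomerised by the thermal diaxial-to-diequatorial rearrangement of vicinal dihalides (warming in 1,1,1,3,3,3-hexafluoropropan-2-ol). In this rearrangement the two halogens change places, each on its own ring face, through a halonium/halide ion pair. The product, which can no longer ionise with anchimeric assistance, is 21, where the route is rejoined.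

Step 10. The reagent has to override the inherent preference of the 5-substituted enone for hydride attack that gives the cis alcohol, so facial selectivity may be poor. The fallback sets out from 17.
- Luche reduction (NaBH4, CeCl3·7H2O, MeOH, −78 °C) should give the cis-allylic alcohol (1S,5S)-5-[(2S,3R,5R)-5-bromo-3,6-dihydroxy-6-methyl-2-(naphthalen-2-ylmethoxy)heptan-3-yl]-2-methylcyclohex-2-en-1-ol F9.
- Mitsunobu inversion with benzoic acid (PPh3, diisopropyl azodicarboxylate) gives the benzoate (1R,5S)-5-[(2S,3R,5R)-5-bromo-3,6-dihydroxy-6-methyl-2-(naphthalen-2-ylmethoxy)heptan-3-yl]-2-methylcyclohex-2-en-1-yl benzoate F10.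
- Reductive ester cleavage with i-Bu2AlH at −78 °C, which is not basic toward the side-chain bromohydrin, comes back to the route at 18.

Further compounds
F1 | step 6 | (4RS,5S)-1,1-diethoxy-5-(naphthalen-2-ylmethoxy)hex-2-yn-4-ol | C[C@H](OCc1ccc2ccccc2c1)C(O)C#CC(OCC)OCC
F2 | step 6 | (2E,4RS,5S)-1,1-diethoxy-5-(naphthalen-2-ylmethoxy)hex-2-en-4-ol | C[C@H](OCc1ccc2ccccc2c1)C(O)/C=C/C(OCC)OCC
F3 | step 6 | (2E,4RS,5S)-4-[tert-butyl(dimethyl)silyloxy]-1,1-diethoxy-5-(naphthalen-2-ylmethoxy)hex-2-ene | C[C@H](OCc1ccc2ccccc2c1)C(O[Si](C)(C)C(C)(C)C)/C=C/C(OCC)OCC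
F4 | step 6 | (2E,4RS,5S)-4-[tert-butyl(dimethyl)silyloxy]-5-(naphthalen-2-ylmethoxy)hex-2-enal | C[C@H](OCc1ccc2ccccc2c1)C(O[Si](C)(C)C(C)(C)C)/C=C/C=O
F5 | step 6 | (5S)-5-[(1RS,2S)-1-[tert-butyl(dimethyl)silyloxy]-2-(naphthalen-2-ylmethoxy)propyl]-2-methylcyclohex-2-en-1-one | C[C@H](OCc1ccc2ccccc2c1)C(O[Si](C)(C)C(C)(C)C)[C@H]1CC=C(C)C(=O)C1
F6 | step 6 | (5S)-5-[(1RS,2S)-1-hydroxy-2-(naphthalen-2-ylmethoxy)propyl]-2-methylcyclohex-2-en-1-one | C[C@H](OCc1ccc2ccccc2c1)C(O)[C@H]1CC=C(C)C(=O)C1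
F7 | step 6 | (5S)-2-methyl-5-[(2S)-2-(naphthalen-2-ylmethoxy)propanoyl]cyclohex-2-en-1-one | C[C@H](OCc1ccc2ccccc2c1)C(=O)[C@H]1CC=C(C)C(=O)C1
F8 | step 12 | (2S,3R,5R)-5-bromo-3-[(1S,3R,4R)-4-bromo-3-chloro-4-methylcyclohexyl]-6-methyl-2-(naphthalen-2-ylmethoxy)heptane-3,6-diol | C[C@H](OCc1ccc2ccccc2c1)[C@@](O)(C[C@@H](Br)C(C)(C)O)[C@H]1CC[C@@](C)(Br)[C@H](Cl)C1
F9 | step 10 | (1S,5S)-5-[(2S,3R,5R)-5-bromo-3,6-dihydroxy-6-methyl-2-(naphthalen-2-ylmethoxy)heptan-3-yl]-2-methylcyclohex-2-en-1-ol | C[C@H](OCc1ccc2ccccc2c1)[C@@](O)(C[C@@H](Br)C(C)(C)O)[C@H]1CC=C(C)[C@@H](O)C1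
F10 | step 10 | (1R,5S)-5-[(2S,3R,5R)-5-bromo-3,6-dihydroxy-6-methyl-2-(naphthalen-2-ylmethoxy)heptan-3-yl]-2-methylcyclohex-2-en-1-yl benzoate | C[C@H](OCc1ccc2ccccc2c1)[C@@](O)(C[C@@H](Br)C(C)(C)O)[C@H]1CC=C(C)[C@H](OC(=O)c2ccccc2)C1
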